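**Retrosynthetic overview**
- Aryl–C2/C5 bonds: both 4-oxyphenyl groups come from 4-bromophenol 1 (as acetate 2), joined twice to furan 3 by C–H arylation to give 2,5-diarylfuran 4.
- Aroyl carbons: resorcinol 5 is formylated to aldehyde 6 and acetylated to 7, the acyl-radical precursor.
- Key disconnection, C3–C(=O) and C4–C(=O): two successive radical hydroacylations of 4 by 7, through dihydrofuran 8, give racemic hexaacetate 9; all four stereocentres arise here.
- End game: 9 is resolved to 10 and deacetylated to the target 11.
- Ring order: no ring is closed by cyclisation; the benzene rings are bought, and the tetrahydrofuran ring is the furan ring of 3, saturated in the key step.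

Assumption: the SMILES defines the target as the C2-symmetric (2S,3R,4R,5S) isomer (2,3-cis, 3,4-trans, 4,5-cis, 2,5-trans), and a preparative resolution on a chiral phase is counted as one step.

**Step 1**
Reactants: 1 4-bromophenol
Product: 2 4-bromophenyl acetate
Conditions: Ac2O (1.2 equiv), pyridine (1.5 equiv), CH2Cl2, 0 °C to rt
Reagents that add atoms: acetic anhydride, CC(=O)OC(C)=O
Why: O-acetylation (nucleophilic acyl substitution) masks the phenol as an ester that tolerates palladium/acetate at 140 °C and does not quench carbon radicals; no stereocentre is formed.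

**Step 2**
Reactants: 2 4-bromophenyl acetate (2.5 equiv); 3 furan
Product: 4 2,5-bis(4-acetoxyphenyl)furan
Conditions: Pd(OAc)2 (2 mol%), KOAc (3 equiv), DMAc, 140 °C, sealed tube
Reagents that add atoms: none
Why: Palladium-catalysed direct C–H arylation (carboxylate-assisted concerted metalation–deprotonation) is selective for the α positions of furan, the 2-arylfuran reacts faster than furan so excess bromide drives it to the 2,5-diaryl compound, and acetate as the base cannot degrade the aryl acetates; no stereocentre is formed.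

**Step 3**
Reactants: 5 resorcinol
Product: 6 2,4-dihydroxybenzaldehyde
Conditions: POCl3 (1.2 equiv), DMF (1.5 equiv), MeCN, −15 °C to rt; then H2O, 50 °C
Reagents that add atoms: N,N-dimethylformamide, CN(C)C=O (formyl carbon); water, O (formyl oxygen)
Why: Vilsmeier–Haack formylation; the chloroiminium ion attacks C4 of resorcinol (para to one hydroxyl, ortho to the other), the iminium salt precipitates and so is not formylated twice, and hydrolysis gives the aldehyde; no stereocentre is formed.

**Step 4**
Reactants: 6 2,4-dihydroxybenzaldehyde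
Product: 7 2,4-diacetoxybenzaldehyde
Conditions: Ac2O (2.5 equiv), Et3N (3 equiv), DMAP (5 mol%), CH2Cl2, 0 °C to rt
Reagents that add atoms: acetic anhydride, CC(=O)OC(C)=O
Why: DMAP-catalysed O-acetylation caps both phenols, including the hydrogen-bonded ortho one, so that no phenolic O–H can intercept the radicals of the next step; no stereocentre is formed.

**Step 5**
Reactants: 4 2,5-bis(4-acetoxyphenyl)furan; 7 2,4-diacetoxybenzaldehyde (5 equiv)
Product: 9 racemic [(2S*,3R*,4R*,5S*)-2,5-bis(4-acetoxyphenyl)tetrahydrofuran-3,4-diyl]bis[(2,4-diacetoxyphenyl)methanone], via cis-3-aroyl-2,3-dihydrofuran monoadduct 8 (not isolated)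
Conditions: 4CzIPN (2 mol%), quinuclidine (20 mol%), 1-adamantanethiol (30 mol%), MeCN (degassed), 450 nm LEDs, 25 °C
Reagents that add atoms: none
Why: Proposed new method: a photochemical dual hydrogen-atom-transfer hydroacylation run twice through the furan ring; excited 4CzIPN oxidises quinuclidine, the aminium radical cation takes the hydridic formyl hydrogen of 7, the aroyl radical adds to C3 of 4 because this gives an α-oxy benzylic radical at C2 whose stabilisation outweighs the lost furan resonance energy (about 16 kcal/mol), and the bulky thiol hands H to C2 on the face away from the new aroyl group so that aryl and aroyl end up cis in 8; the second aroyl radical adds to C4 of the cyclic enol ether 8 anti to the C3 aroyl group (3,4-trans) and the C5 radical again accepts H anti to its aroyl neighbour (4,5-cis, therefore 2,5-trans), giving the cis,trans,cis racemate 9 with every atom of 4 and of two molecules of 7 in the product; because abstraction (aminium radical) and donation (thiol) are done by different species, C2–H and C5–H of 8 and 9 stay under kinetic rather than thermodynamic control; closest known reaction types are quinuclidine-mediated acyl radical formation from aldehydes, thiol-terminated radical hydroacylation of enol ethers, and the quinuclidine/thiol photochemical epimerisation of carbinol centres to the less stable isomer.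

**Step 6**
Reactants: 9 racemic hexaacetate
Product: 10 [(2S,3R,4R,5S)-2,5-bis(4-acetoxyphenyl)tetrahydrofuran-3,4-diyl]bis[(2,4-diacetoxyphenyl)methanone]
Conditions: preparative SFC, amylose tris(3,5-dimethylphenylcarbamate) on silica, CO2/iPrOH 65:35, 35 °C
Reagents that add atoms: none
Why: Resolution of a racemate by chromatography on a chiral stationary phase; no bond is made or broken, so the relative configuration from step 5 is kept and the absolute configuration is fixed by taking the (2S,3R,4R,5S) band, assigned by ECD (exciton couplet of the two aroyl chromophores against calculation) and by the optical rotation of a deacetylated sample against natural material.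

**Step 7**
Reactants: 10 (2S,3R,4R,5S)-hexaacetate
Product: 11 [(2S,3R,4R,5S)-2,5-bis(4-hydroxyphenyl)tetrahydrofuran-3,4-diyl]bis[(2,4-dihydroxyphenyl)methanone]
Conditions: NH4OAc (20 equiv), MeOH, 25 °C; pH 6 phosphate buffer work-up
Reagents that add atoms: none
Why: Ammonium-acetate-mediated methanolysis (transesterification) of aryl acetates at near-neutral pH; phenyl esters are cleaved much faster than the C3/C4 ketone α-hydrogens enolise or the p-hydroxybenzyl ether ionises, so all four stereocentres are retained.

**Compound list**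
1 | 4-bromophenol | Oc1ccc(Br)cc1 | starting material
2 | 4-bromophenyl acetate | CC(=O)Oc1ccc(Br)cc1 | intermediate
3 | furan | c1ccoc1 | starting material
4 | 2,5-bis(4-acetoxyphenyl)furan | CC(=O)Oc1ccc(cc1)-c1ccc(o1)-c1ccc(OC(C)=O)cc1 | intermediate
5 | resorcinol (benzene-1,3-diol) | Oc1cccc(O)c1 | starting material
6 | 2,4-dihydroxybenzaldehyde | O=Cc1ccc(O)cc1O | intermediate
7 | 2,4-diacetoxybenzaldehyde (4-formyl-1,3-phenylene diacetate) | CC(=O)Oc1ccc(C=O)c(OC(C)=O)c1 | intermediate
8 | racemic cis-(2S*,3R*)-2,5-bis(4-acetoxyphenyl)-3-(2,4-diacetoxybenzoyl)-2,3-dihydrofuran, one enantiomer drawn, not isolated | O=C(c1ccc(OC(C)=O)cc1OC(C)=O)[C@@H]1C=C(c2ccc(OC(C)=O)cc2)O[C@@H]1c1ccc(OC(C)=O)cc1 | intermediate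
9 | racemic [(2S*,3R*,4R*,5S*)-2,5-bis(4-acetoxyphenyl)tetrahydrofuran-3,4-diyl]bis[(2,4-diacetoxyphenyl)methanone], 2,3-cis, 3,4-trans, 4,5-cis, one enantiomer drawn | O=C(c1ccc(OC(C)=O)cc1OC(C)=O)[C@@H]1[C@@H](C(=O)c2ccc(OC(C)=O)cc2OC(C)=O)[C@@H](c2ccc(OC(C)=O)cc2)O[C@@H]1c1ccc(OC(C)=O)cc1 | intermediate
10 | [(2S,3R,4R,5S)-2,5-bis(4-acetoxyphenyl)tetrahydrofuran-3,4-diyl]bis[(2,4-diacetoxyphenyl)methanone], single enantiomer | O=C(c1ccc(OC(C)=O)cc1OC(C)=O)[C@@H]1[C@@H](C(=O)c2ccc(OC(C)=O)cc2OC(C)=O)[C@@H](c2ccc(OC(C)=O)cc2)O[C@@H]1c1ccc(OC(C)=O)cc1 | intermediate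
11 | [(2S,3R,4R,5S)-2,5-bis(4-hydroxyphenyl)tetrahydrofuran-3,4-diyl]bis[(2,4-dihydroxyphenyl)methanone] (CNP0237262.3) | O=C(c1ccc(O)cc1O)[C@@H]1[C@@H](C(=O)c2ccc(O)cc2O)[C@@H](c2ccc(O)cc2)O[C@@H]1c1ccc(O)cc1 | target

**Totals and risks**
Total step count: 7. Longest linear sequence: 5 (steps 1, 2, 5, 6, 7; the branch through steps 3 and 4 is equally long).

Most likely to fail, first: step 5. The aroyl radical may add too slowly to the aromatic furan, or the last hydrogen delivery at C5 may be steered by the C2 aryl and C3 aroyl groups on the other face, giving the 2,5-cis isomer. The fallback builds the ring by a [3+2] cycloaddition and corrects C5 afterwards; it sets out from 2 and 5 and comes back at 9.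
- 2 is coupled twice with ethylene (C=C; Pd(OAc)2, P(o-tol)3, NaOAc, DMAc, 110 °C, double Heck reaction) to (E)-4,4'-diacetoxystilbene F1.
- F1 is epoxidised (mCPBA, NaHCO3, CH2Cl2, 0 °C) to racemic trans-2,3-bis(4-acetoxyphenyl)oxirane F2.
- Resorcinol 5 is acylated at C4 with fumaryl chloride (O=C(Cl)/C=C/C(Cl)=O; AlCl3, PhNO2, 50 °C, Friedel–Crafts/Fries acylation) to (E)-1,4-bis(2,4-dihydroxyphenyl)but-2-ene-1,4-dione F3, which is acetylated (Ac2O, pyridine) to (E)-1,4-bis(2,4-diacetoxyphenyl)but-2-ene-1,4-dione F4.
- Irradiation of F2 and F4 with 2,4,6-triphenylpyrylium tetrafluoroborate (5 mol%, MeCN, 420 nm) opens the epoxide radical cation to the exo,exo carbonyl ylide. This adds to F4 with retention of the trans-diaroyl geometry and gives racemic [(2S*,3R*,4R*,5R*)-2,5-bis(4-acetoxyphenyl)tetrahydrofuran-3,4-diyl]bis[(2,4-diacetoxyphenyl)methanone] F5, the 2,5-cis cycloadduct.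
- F5 differs from 9 only at C5. The catalyst trio of step 5 without aldehyde (4CzIPN, quinuclidine, 1-adamantanethiol, MeCN, 450 nm) abstracts the benzylic α-oxy hydrogen, and the thiol returns it anti to the C4 aroyl group, which converts F5 into 9.

Second: step 2. The double C–H arylation may stop at the monoaryl furan, or acetate exchange at 140 °C may erode the esters. The fallback makes both aryl–furan bonds by cross-coupling of two prefunctionalised partners; it sets out from 2 and 3 and comes back at 4.
- 2 is borylated (bis(pinacolato)diboron, Pd(dppf)Cl2, KOAc, dioxane, 80 °C, Miyaura borylation) to 4-(4,4,5,5-tetramethyl-1,3,2-dioxaborolan-2-yl)phenyl acetate F6.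
- Furan 3 is dibrominated (N-bromosuccinimide, 2 equiv, DMF, 0 °C) to 2,5-dibromofuran F7.
- Suzuki–Miyaura coupling of F7 with 2.2 equiv of F6 (Pd(PPh3)4, K3PO4, dioxane/H2O 10:1, 70 °C) gives 4.

Third: step 7. Six esters must be cleaved without enolising C3/C4 and without opening the p-hydroxybenzyl ether. The fallback removes the acetyl groups with an enzyme instead of a nucleophile in solution; it sets out from 10 and comes back at 11. Immobilised Candida antarctica lipase B in tert-butyl methyl ether/n-butanol (10:1) at 35 °C passes the acetyl groups through the acyl-enzyme to butanol at neutral pH and gives 11 directly. This makes no new compound, F0.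

**Further compounds**
F1 | step 5 | (E)-4,4'-diacetoxystilbene | CC(=O)Oc1ccc(/C=C/c2ccc(OC(C)=O)cc2)cc1
F2 | step 5 | racemic trans-2,3-bis(4-acetoxyphenyl)oxirane, one enantiomer drawn | CC(=O)Oc1ccc(cc1)[C@@H]1O[C@H]1c1ccc(OC(C)=O)cc1
F3 | step 5 | (E)-1,4-bis(2,4-dihydroxyphenyl)but-2-ene-1,4-dione | O=C(/C=C/C(=O)c1ccc(O)cc1O)c1ccc(O)cc1O
F4 | step 5 | (E)-1,4-bis(2,4-diacetoxyphenyl)but-2-ene-1,4-dione | CC(=O)Oc1ccc(C(=O)/C=C/C(=O)c2ccc(OC(C)=O)cc2OC(C)=O)c(OC(C)=O)c1
F5 | step 5 | racemic [(2S*,3R*,4R*,5R*)-2,5-bis(4-acetoxyphenyl)tetrahydrofuran-3,4-diyl]bis[(2,4-diacetoxyphenyl)methanone], one enantiomer drawn | O=C(c1ccc(OC(C)=O)cc1OC(C)=O)[C@@H]1[C@@H](C(=O)c2ccc(OC(C)=O)cc2OC(C)=O)[C@H](c2ccc(OC(C)=O)cc2)O[C@@H]1c1ccc(OC(C)=O)cc1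
F6 | step 2 | 4-(4,4,5,5-tetramethyl-1,3,2-dioxaborolan-2-yl)phenyl acetate | CC(=O)Oc1ccc(cc1)B1OC(C)(C)C(C)(C)O1
F7 | step 2 | 2,5-dibromofuran | Brc1ccc(Br)o1
F0 | step 7 | none | none
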